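**Strategy**

The plan cuts the 1,2-dioxane at C4–C5 (C1 = lactone carbonyl, C3 = peroxy methine, C4 = methyl-bearing lactone carbon, C6 = quaternary peroxy carbon). This is the one ring bond whose two carbons carry no peroxide oxygen, so it can be made as an olefin by ring-closing metathesis while the O–O bond already links two enantiopure fragments. One operation thus closes the 3,6-dihydro-1,2-dioxine and leaves the C4=C5 alkene needed for cis-iodolactonisation. The substrate is an acyclic diallylic peroxide: C3 carries isopropenyl and a free CH2CO2H arm, C6 carries vinyl, methyl and the 10-phenyldecyl chain.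

Key step: step 13

Remarks on the chemistry:
- C1 is carried as a silyl ether through peroxide formation and as the free acid through the metathesis. A β-sulfonyloxy ester would eliminate under the basic peroxide alkylation, and a late ester hydrolysis would expose the base-labile C3–H of the dihydrodioxine to hydroxide.
- (R)-2-Methylglycidol leads to the required (S)-epoxide only because the chain enters at the oxirane CH2 and the ring is re-closed onto the former CH2OTs carbon; direct displacement of the sulfonate would give the enantiomer.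
- Assumption: both enantiomers of 2-methylglycidol and of HYTRA are purchased; the sense of the HYTRA aldol with methacrolein is taken from its isobutyraldehyde analogue.

**Route**

Step 1
Reactants: 1 phenylmagnesium bromide; 2 1,9-dibromononane
Product: 3 (9-bromononyl)benzene
Conditions: Li2CuCl4 (3 mol%), THF, 0 °C → rt; 2 in threefold excess
Reagents that add atoms: none
Why: Copper-catalysed Kochi-type coupling of an aryl Grignard reagent with a primary alkyl bromide; the excess dibromide should suppress double arylation and is recovered by distillation.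

Step 2
Reactants: 4 (R)-2-methylglycidol
Product: 5 [(2S)-2-methyloxiran-2-yl]methyl 4-methylbenzenesulfonate
Conditions: TsCl, Et3N, DMAP (cat.), CH2Cl2, 0 °C
Reagents that add atoms: p-toluenesulfonyl chloride, Cc1ccc(cc1)S(Cl)(=O)=O
Why: Sulfonylation of a primary alcohol; the stereocentre is untouched and the descriptor changes to S only because CH2OTs outranks the ring CH2.

Step 3
Reactants: 3 (9-bromononyl)benzene; 5 [(2S)-2-methyloxiran-2-yl]methyl 4-methylbenzenesulfonate
Product: 8 (2S)-2-methyl-2-(10-phenyldecyl)oxirane, via Grignard reagent 6 (not isolated), via hydroxy tosylate 7 (not isolated)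
Conditions: Mg, THF, rt; then 5, CuI (10 mol%), THF, −40 → −20 °C; aq. NH4Cl; crude, K2CO3, MeOH, rt
Reagents that add atoms: none
Why: Grignard formation, copper-catalysed epoxide opening at the oxirane CH2 (the neopentyl-type CH2OTs is much slower) and Williamson ring closure of the tertiary alkoxide onto the CH2OTs carbon; no bond to the stereocentre is broken, and the exchange of roles of the two CH2 groups makes the product S.

Step 4
Reactants: 8 (2S)-2-methyl-2-(10-phenyldecyl)oxirane
Product: 9 (2R)-2-hydroperoxy-2-methyl-12-phenyldodecan-1-ol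
Conditions: H2O2 (anhydrous, in Et2O), phosphomolybdic acid (3 mol%), Et2O, rt
Reagents that add atoms: hydrogen peroxide, OO
Why: Acid-catalysed perhydrolysis of a 2,2-dialkyl oxirane (borderline-SN2 epoxide opening) in which H2O2 attacks the tertiary carbon anti to the departing oxygen, so C6 is set with inversion (S-epoxide to R-hydroperoxide).

Step 5
Reactants: 10 (S)-HYTRA, (1S)-2-hydroxy-1,2,2-triphenylethyl acetate; 11 methacrolein
Product: 12 (1S)-2-hydroxy-1,2,2-triphenylethyl (3S)-3-hydroxy-4-methylpent-4-enoate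
Conditions: LDA (2.1 equiv), THF, −78 → 0 °C; then 11, THF/2-methylbutane, −125 °C; aq. NH4Cl; recrystallisation
Reagents that add atoms: none
Why: HYTRA acetate aldol addition of the doubly lithiated ester enolate; the auxiliary stereocentre controls the aldehyde face, the (S)-auxiliary should give the (3S)-carbinol, and crystallisation should remove the minor diastereomer.

Step 6
Reactants: 12 (1S)-2-hydroxy-1,2,2-triphenylethyl (3S)-3-hydroxy-4-methylpent-4-enoate
Product: 13 (3S)-4-methylpent-4-ene-1,3-diol
Conditions: LiAlH4, THF, 0 °C → rt; Fieser work-up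
Reagents that add atoms: none
Why: Hydride reduction of the ester cleaves the auxiliary (recoverable as the triphenylethanediol) and gives the 1,3-diol without touching the carbinol centre or the 1,1-disubstituted alkene.

Step 7
Reactants: 13 (3S)-4-methylpent-4-ene-1,3-diol
Product: 14 (3S)-1-[(tert-butyldimethylsilyl)oxy]-4-methylpent-4-en-3-ol
Conditions: TBSCl (1.05 equiv), imidazole, CH2Cl2, −10 °C
Reagents that add atoms: tert-butyldimethylsilyl chloride, CC(C)(C)[Si](C)(C)Cl
Why: Silylation selective for the primary over the secondary allylic hydroxyl on steric grounds.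

Step 8
Reactants: 14 (3S)-1-[(tert-butyldimethylsilyl)oxy]-4-methylpent-4-en-3-ol; 9 (2R)-2-hydroperoxy-2-methyl-12-phenyldodecan-1-ol
Product: 16 (2R)-2-({(3R)-1-[(tert-butyldimethylsilyl)oxy]-4-methylpent-4-en-3-yl}peroxy)-2-methyl-12-phenyldodecan-1-ol, via allylic mesylate 15 (not isolated)
Conditions: Ms2O, i-Pr2NEt, CH2Cl2, −30 °C; crude 15, then 9, CsOH·H2O (1 equiv), DMF, 0 °C
Reagents that add atoms: none
Why: Williamson-type SN2 O-alkylation of a caesium alkylperoxide by a secondary sulfonate, which sets C3 with inversion (S to R); one equivalent of base deprotonates only the more acidic OOH, Ms2O keeps chloride out, and the electrophile has no acidifying carbonyl, so E1cB elimination is excluded.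

Step 9
Reactants: 16 (2R)-2-({(3R)-1-[(tert-butyldimethylsilyl)oxy]-4-methylpent-4-en-3-yl}peroxy)-2-methyl-12-phenyldodecan-1-ol
Product: 17 (2R)-2-({(3R)-1-[(tert-butyldimethylsilyl)oxy]-4-methylpent-4-en-3-yl}peroxy)-2-methyl-12-phenyldodecanal
Conditions: Dess–Martin periodinane, CH2Cl2, 0 °C → rt
Reagents that add atoms: none
Why: Dess–Martin oxidation of the primary alcohol to a non-enolisable α-peroxy aldehyde under conditions that leave the O–O bond, the silyl ether and the alkene alone.

Step 10
Reactants: 17 (2R)-2-({(3R)-1-[(tert-butyldimethylsilyl)oxy]-4-methylpent-4-en-3-yl}peroxy)-2-methyl-12-phenyldodecanal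
Product: 18 tert-butyldimethyl{[(3R)-4-methyl-3-{[(3R)-3-methyl-13-phenyltridec-1-en-3-yl]peroxy}pent-4-en-1-yl]oxy}silane
Conditions: Ph3PCH3Br, KHMDS, THF, 0 °C; then 17, −78 → 0 °C
Reagents that add atoms: methyltriphenylphosphonium bromide, C[P+](c1ccccc1)(c1ccccc1)c1ccccc1.[Br-]
Why: Wittig methylenation; at low temperature the ylide should add to the aldehyde (no α-hydrogen) much faster than it can deprotonate C3–H or attack the peroxide.

Step 11
Reactants: 18 tert-butyldimethyl{[(3R)-4-methyl-3-{[(3R)-3-methyl-13-phenyltridec-1-en-3-yl]peroxy}pent-4-en-1-yl]oxy}silane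
Product: 19 (3R)-4-methyl-3-{[(3R)-3-methyl-13-phenyltridec-1-en-3-yl]peroxy}pent-4-en-1-ol
Conditions: HF·pyridine, pyridine, THF, 0 °C → rt
Reagents that add atoms: none
Why: Fluoride desilylation under buffered, non-basic conditions, chosen over TBAF because base could start Kornblum–DeLaMare fragmentation at C3–H.

Step 12
Reactants: 19 (3R)-4-methyl-3-{[(3R)-3-methyl-13-phenyltridec-1-en-3-yl]peroxy}pent-4-en-1-ol
Product: 20 (3R)-4-methyl-3-{[(3R)-3-methyl-13-phenyltridec-1-en-3-yl]peroxy}pent-4-enoic acid
Conditions: TEMPO (20 mol%), PhI(OAc)2 (2.2 equiv), MeCN/H2O, rt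
Reagents that add atoms: water, O
Why: Oxoammonium (TEMPO/PhI(OAc)2) oxidation of the primary alcohol through the aldehyde hydrate to the acid in one pot at near-neutral pH, so the β-peroxy aldehyde is never exposed to base.

Step 13
Reactants: 20 (3R)-4-methyl-3-{[(3R)-3-methyl-13-phenyltridec-1-en-3-yl]peroxy}pent-4-enoic acid
Product: 21 2-[(3R,6R)-4,6-dimethyl-6-(10-phenyldecyl)-3,6-dihydro-1,2-dioxin-3-yl]acetic acid
Conditions: Hoveyda–Grubbs II (10 mol%, two portions), toluene (5 mM), 50 °C, argon sparge
Reagents that add atoms: none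
Why: The phosphine-free ruthenium carbene should first exchange onto the monosubstituted vinyl group at C6, and the resulting C5 alkylidene then adds [2+2] to the isopropenyl C=C and cycloreverts to release the ring and Ru=CH2. The closest known chemistry is ruthenium-catalysed ring-closing metathesis of dialkenyl dialkyl peroxides, and of dienes to trisubstituted cyclohexenes beside a quaternary carbon. The one ring is closed as a six-membered 3,6-dihydro-1,2-dioxine from a 1,7-diene that has the O–O unit inside the tether, by forming C4=C5 with loss of ethene, which the argon stream removes. No stereocentre is formed; C3 and C6 are already in place and are not touched by a neutral carbene. The step needs chemoselectivity for C=C over O–O and over olefin migration: the catalyst carries no free phosphine that could reduce the peroxide, high dilution disfavours dimerisation, and the fully substituted C6 together with the gauche C–O–O–C unit favours the folded conformer. The free acid is tolerated by ruthenium carbenes and should damp hydride-mediated isomerisation.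

Step 14
Reactants: 21 2-[(3R,6R)-4,6-dimethyl-6-(10-phenyldecyl)-3,6-dihydro-1,2-dioxin-3-yl]acetic acid
Product: 22 (3R,4R,4aS,7aR)-4-iodo-3,4a-dimethyl-3-(10-phenyldecyl)tetrahydrofuro[3,2-c][1,2]dioxin-6(3H)-one
Conditions: I2, NaHCO3, MeCN/H2O, 0 °C → rt, dark
Reagents that add atoms: iodine, II
Why: Iodolactonisation (5-exo); the carboxylate tethered at C3 can reach C4 only on its own face, so the γ-lactone is cis-fused and C4 is set by C3, with iodine anti at C5.

Step 15
Reactants: 22 (3R,4R,4aS,7aR)-4-iodo-3,4a-dimethyl-3-(10-phenyldecyl)tetrahydrofuro[3,2-c][1,2]dioxin-6(3H)-one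
Product: 23 (3R,4aR,7aR)-3,4a-dimethyl-3-(10-phenyldecyl)tetrahydrofuro[3,2-c][1,2]dioxin-6(3H)-one
Conditions: Bu3SnH, Et3B (cat.), air, toluene, 0 °C → rt
Reagents that add atoms: none
Why: Radical-chain hydrodeiodination with tin hydride; the ring-bound C5 radical cannot reach the in-line geometry for attack on the O–O bond, low-temperature initiation spares the peroxide, and only the C5 centre is erased.

**Compound list**

1 | phenylmagnesium bromide | Br[Mg]c1ccccc1 | starting material
2 | 1,9-dibromononane | BrCCCCCCCCCBr | starting material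
3 | (9-bromononyl)benzene | BrCCCCCCCCCc1ccccc1 | intermediate
4 | (R)-2-methylglycidol | C[C@@]1(CO)CO1 | starting material
5 | [(2S)-2-methyloxiran-2-yl]methyl 4-methylbenzenesulfonate | C[C@@]1(COS(=O)(=O)c2ccc(C)cc2)CO1 | intermediate
6 | (9-phenylnonyl)magnesium bromide | Br[Mg]CCCCCCCCCc1ccccc1 | intermediate
7 | (2S)-2-hydroxy-2-methyl-12-phenyldodecyl 4-methylbenzenesulfonate | C[C@@](O)(COS(=O)(=O)c1ccc(C)cc1)CCCCCCCCCCc1ccccc1 | intermediate
8 | (2S)-2-methyl-2-(10-phenyldecyl)oxirane | C[C@@]1(CO1)CCCCCCCCCCc1ccccc1 | intermediate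
9 | (2R)-2-hydroperoxy-2-methyl-12-phenyldodecan-1-ol | C[C@](OO)(CO)CCCCCCCCCCc1ccccc1 | intermediate
10 | (S)-HYTRA, (1S)-2-hydroxy-1,2,2-triphenylethyl acetate | CC(=O)O[C@@H](c1ccccc1)C(O)(c1ccccc1)c1ccccc1 | starting material
11 | methacrolein | C=C(C)C=O | starting material
12 | (1S)-2-hydroxy-1,2,2-triphenylethyl (3S)-3-hydroxy-4-methylpent-4-enoate | C=C(C)[C@@H](O)CC(=O)O[C@@H](c1ccccc1)C(O)(c1ccccc1)c1ccccc1 | intermediate
13 | (3S)-4-methylpent-4-ene-1,3-diol | C=C(C)[C@@H](O)CCO | intermediate
14 | (3S)-1-[(tert-butyldimethylsilyl)oxy]-4-methylpent-4-en-3-ol | C=C(C)[C@@H](O)CCO[Si](C)(C)C(C)(C)C | intermediate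
15 | (3S)-1-[(tert-butyldimethylsilyl)oxy]-4-methylpent-4-en-3-yl methanesulfonate | C=C(C)[C@@H](OS(C)(=O)=O)CCO[Si](C)(C)C(C)(C)C | intermediate
16 | (2R)-2-({(3R)-1-[(tert-butyldimethylsilyl)oxy]-4-methylpent-4-en-3-yl}peroxy)-2-methyl-12-phenyldodecan-1-ol | C=C(C)[C@H](OO[C@@](C)(CO)CCCCCCCCCCc1ccccc1)CCO[Si](C)(C)C(C)(C)C | intermediate
17 | (2R)-2-({(3R)-1-[(tert-butyldimethylsilyl)oxy]-4-methylpent-4-en-3-yl}peroxy)-2-methyl-12-phenyldodecanal | C=C(C)[C@H](OO[C@@](C)(C=O)CCCCCCCCCCc1ccccc1)CCO[Si](C)(C)C(C)(C)C | intermediate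
18 | tert-butyldimethyl{[(3R)-4-methyl-3-{[(3R)-3-methyl-13-phenyltridec-1-en-3-yl]peroxy}pent-4-en-1-yl]oxy}silane | C=C(C)[C@H](OO[C@@](C)(C=C)CCCCCCCCCCc1ccccc1)CCO[Si](C)(C)C(C)(C)C | intermediate
19 | (3R)-4-methyl-3-{[(3R)-3-methyl-13-phenyltridec-1-en-3-yl]peroxy}pent-4-en-1-ol | C=C(C)[C@H](OO[C@@](C)(C=C)CCCCCCCCCCc1ccccc1)CCO | intermediate
20 | (3R)-4-methyl-3-{[(3R)-3-methyl-13-phenyltridec-1-en-3-yl]peroxy}pent-4-enoic acid | C=C[C@@](C)(CCCCCCCCCCc1ccccc1)OO[C@H](CC(=O)O)C(C)=C | intermediate
21 | 2-[(3R,6R)-4,6-dimethyl-6-(10-phenyldecyl)-3,6-dihydro-1,2-dioxin-3-yl]acetic acid | C[C@@]1(CCCCCCCCCCc2ccccc2)C=C(C)[C@@H](CC(=O)O)OO1 | intermediate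
22 | (3R,4R,4aS,7aR)-4-iodo-3,4a-dimethyl-3-(10-phenyldecyl)tetrahydrofuro[3,2-c][1,2]dioxin-6(3H)-one | C[C@@]1(CCCCCCCCCCc2ccccc2)[C@H](I)[C@@]2(C)OC(=O)C[C@H]2OO1 | intermediate
23 | (3R,4aR,7aR)-3,4a-dimethyl-3-(10-phenyldecyl)tetrahydrofuro[3,2-c][1,2]dioxin-6(3H)-one (cis-fused peroxy lactone) | C[C@@]1(CCCCCCCCCCc2ccccc2)C[C@@]2(C)OC(=O)C[C@H]2OO1 | target

**Step count and risks**

Total steps: 15. Longest linear sequence: 11 steps (steps 1, 3, 4, 8–15).

Steps most likely to fail:

1. Step 13. Initiation at the vinyl group beside the quaternary C6 and engagement of the 1,1-disubstituted olefin may both be slow, which gives time for ruthenium-induced O–O cleavage or oligomerisation. The fallback is a relay ring-closing metathesis; it sets out from 17 and returns at 21. Wittig reaction of 17 with the ylide from [2-(allyloxy)ethyl]triphenylphosphonium bromide (KHMDS, THF, −78 °C) should give the relay diene silyl ether F1. HF·pyridine then gives the relay alcohol F2, and TEMPO/PhI(OAc)2 gives the relay acid F3. With Hoveyda–Grubbs II the carbene loads on the unhindered allyl ether terminus, closes to 2,5-dihydrofuran and is thereby placed on C5, from where closure onto the isopropenyl group gives 21.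

2. Step 8. The peroxide anion may attack the alkene terminus (SN2'), or the allylic sulfonate may ionise or eliminate, which would erode the C3 configuration. The fallback is an oxetane opening; it sets out from 13 and returns at 16. Tosylation of the primary hydroxyl (TsCl, pyridine, 0 °C) gives the hydroxy tosylate F4, and KOtBu in THF closes it to the oxetane (2S)-2-(prop-1-en-2-yl)oxetane F5 with retention at the carbinol carbon. Lewis-acid-catalysed opening of F5 by hydroperoxide 9 (TMSOTf cat., Et2O, −78 → −20 °C), a known invertive peroxidation of oxetanes at the substituted carbon, should give the peroxy diol F6. Silylation of the less hindered primary hydroxyl (TBSCl, imidazole, −20 °C) then gives 16.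

3. Step 10. The basic ylide may start fragmentation at C3–H (Kornblum–DeLaMare) or attack the O–O bond faster than it olefinates the hindered aldehyde. The fallback is a Peterson olefination; it sets out from 17 and returns at 19. Addition of (trimethylsilyl)methylmagnesium chloride (THF, −78 °C) gives the β-hydroxysilane F7 as a mixture of carbinol epimers, both of which are productive. Aqueous HF in MeCN then effects the acid-promoted elimination and removes the silyl ether in the same operation, giving 19 directly.

**Further compounds**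

F1 | step 13 | tert-butyldimethyl{[(3R)-4-methyl-3-({(2Z,4R)-4-methyl-14-phenyl-1-(prop-2-en-1-yloxy)tetradec-2-en-4-yl}peroxy)pent-4-en-1-yl]oxy}silane | C=C(C)[C@H](OO[C@@](C)(/C=C\COCC=C)CCCCCCCCCCc1ccccc1)CCO[Si](C)(C)C(C)(C)C
F2 | step 13 | (3R)-4-methyl-3-({(2Z,4R)-4-methyl-14-phenyl-1-(prop-2-en-1-yloxy)tetradec-2-en-4-yl}peroxy)pent-4-en-1-ol | C=C(C)[C@H](OO[C@@](C)(/C=C\COCC=C)CCCCCCCCCCc1ccccc1)CCO
F3 | step 13 | (3R)-4-methyl-3-({(2Z,4R)-4-methyl-14-phenyl-1-(prop-2-en-1-yloxy)tetradec-2-en-4-yl}peroxy)pent-4-enoic acid | C=C(C)[C@H](OO[C@@](C)(/C=C\COCC=C)CCCCCCCCCCc1ccccc1)CC(=O)O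
F4 | step 8 | (3S)-3-hydroxy-4-methylpent-4-en-1-yl 4-methylbenzenesulfonate | C=C(C)[C@@H](O)CCOS(=O)(=O)c1ccc(C)cc1
F5 | step 8 | (2S)-2-(prop-1-en-2-yl)oxetane | C=C(C)[C@@H]1CCO1
F6 | step 8 | (2R)-2-{[(3R)-1-hydroxy-4-methylpent-4-en-3-yl]peroxy}-2-methyl-12-phenyldodecan-1-ol | C=C(C)[C@H](OO[C@@](C)(CO)CCCCCCCCCCc1ccccc1)CCO
F7 | step 10 | (3R)-3-({(3R)-1-[(tert-butyldimethylsilyl)oxy]-4-methylpent-4-en-3-yl}peroxy)-3-methyl-13-phenyl-1-(trimethylsilyl)tridecan-2-ol (C2 epimers) | C=C(C)[C@H](OO[C@@](C)(C(O)C[Si](C)(C)C)CCCCCCCCCCc1ccccc1)CCO[Si](C)(C)C(C)(C)C
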